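**Retrosynthetic overview**

- Target 23 is traced back, through C-dimethylation of rings A and E, cleavage of fifteen methyl ethers, five-fold butanoylation and one O-methylation, to phenol 19, the all-aromatic deacyl pentamer.
- The strategy rests on ring C: C1, C3 and C5 carry oxygen, C2 and C4 carry two identical ArCH2 arms, and C6 carries H (later butanoyl). The ring is cut into one two-carbon ketene unit (C1, C6) and two identical MeO–C≡C–CH2Ar units (C2–C3 and C4–C5), i.e. cyclobutenone 14 plus ynol ether 10 (Danheiser benzannulation).
- Cyclobutenone 14 comes from 10 by dichloroketene [2+2] cycloaddition and zinc dechlorination, so ynol ether 10 serves both halves.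
- Ynol ether 10 comes from lithium methoxyacetylide (from trichloroethylene and methanol) and benzylic alcohol 5, which is made by mono-formylation and reduction of bis(2,4,6-trimethoxyphenyl)methane 3 (two molecules of 1,3,5-trimethoxybenzene joined by formaldehyde).
- Ring order: rings A, B, D and E are bought as arenes; the four-membered ring of 14 is made, then ring C (the only ring closed); rings A and E are dearomatised in the last step.

Key step: step 8

Remark: the target has no stereocentre and is drawn as one enol tautomer of rings A and E. "Ar" below means the 2,4,6-trimethoxy-3-[(2,4,6-trimethoxyphenyl)methyl]phenyl group (ring B carrying ring A).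

**Step 1**
Reactants: 1 1,3,5-trimethoxybenzene; 2 formaldehyde
Product: 3 bis(2,4,6-trimethoxyphenyl)methane
Conditions: aq. CH2O (37 %), AcOH, cat. HCl, rt; 1 (6 equiv per CH2O, excess recovered)
Reagents that add atoms: 1,3,5-trimethoxybenzene (second molecule) COc1cc(OC)cc(OC)c1
Why: Acid-catalysed Friedel–Crafts hydroxymethylation of one molecule of 1 gives a 2,4,6-trimethoxybenzyl cation that is captured by a second molecule of 1 with loss of water, and the excess of 1 should hold back further chain growth.

**Step 2**
Reactants: 3 bis(2,4,6-trimethoxyphenyl)methane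
Product: 4 2,4,6-trimethoxy-3-[(2,4,6-trimethoxyphenyl)methyl]benzaldehyde (ArCHO)
Conditions: POCl3 (1 equiv), DMF, CH2Cl2, 0 °C → rt; 3 in threefold excess (recovered); then ice water
Reagents that add atoms: N,N-dimethylformamide CN(C)C=O; water O
Why: Vilsmeier–Haack formylation attacks one of the four equivalent ring carbons flanked by two methoxy groups, the formyl group then deactivates that ring, and the excess of 3 should keep attack on the second ring low.

**Step 3**
Reactants: 4 ArCHO
Product: 5 {2,4,6-trimethoxy-3-[(2,4,6-trimethoxyphenyl)methyl]phenyl}methanol (ArCH2OH)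
Conditions: NaBH4, THF/MeOH, 0 °C; aq. NaHCO3 work-up
Reagents that add atoms: none
Why: Borohydride reduction of the aryl aldehyde proceeds under non-acidic conditions, which avoids ionisation of the acid-labile 2,4,6-trialkoxybenzyl alcohol.

**Step 4**
Reactants: 6 trichloroethylene
Product: 7 (E)-1,2-dichloro-1-methoxyethene
Conditions: MeOH, KH, THF, 0 °C; then 6, –50 °C → rt; distillation
Reagents that add atoms: methanol CO
Why: Methoxide eliminates HCl from 6 to dichloroacetylene and methanol then adds to it in anti fashion (the standard preparation of 1,2-dichlorovinyl ethers), which sets the E geometry.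

**Step 5**
Reactants: 5 ArCH2OH; 7 (E)-1,2-dichloro-1-methoxyethene
Product: 10 1-methoxy-3-Ar-prop-1-yne (ynol ether half), via lithium methoxyacetylide 8 (not isolated), via benzylic mesylate 9 (not isolated)
Conditions: (a) 7, n-BuLi (2 equiv per 7), THF, –78 → –40 °C; (b) 5, n-BuLi (1 equiv), THF, –78 °C, then Ms2O; (c) solution b into a (3 equiv of 8), DMPU, –78 → –20 °C; aq. NaHCO3
Reagents that add atoms: none
Why: Elimination and chlorine–lithium exchange turn 7 into lithium methoxyacetylide, which alkylates at the benzylic carbon (SN2 alkylation of a lithium alkoxyacetylide), and because a 2,4,6-trialkoxybenzyl electrophile ionises readily and would alkylate ring A of a second molecule, it is made from the lithium alkoxide without acid at –78 °C and consumed at once instead of being isolated as a halide.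

**Step 6**
Reactants: 10 1-methoxy-3-Ar-prop-1-yne; 11 trichloroacetyl chloride
Product: 13 4,4-dichloro-3-methoxy-2-(ArCH2)cyclobut-2-en-1-one, via dichloroketene 12 (not isolated)
Conditions: Zn(Cu), Et2O/DME, 0 °C → rt, slow addition of 11
Reagents that add atoms: none
Why: [2+2] cycloaddition of dichloroketene to the ynol ether joins the nucleophilic alkyne carbon remote from oxygen to the ketene carbonyl carbon and so should give the 3-methoxycyclobutenone regioselectively, while DME ties up ZnCl2 so that the ynol ether and the electron-rich rings are spared.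

**Step 7**
Reactants: 13 4,4-dichloro-3-methoxy-2-(ArCH2)cyclobut-2-en-1-one
Product: 14 3-methoxy-2-(ArCH2)cyclobut-2-en-1-one (cyclobutenone half)
Conditions: Zn dust, AcOH, TMEDA, EtOH, 0 °C → rt
Reagents that add atoms: none
Why: Zinc reduction of the α,α-dichloro ketone (reductive dechlorination through the zinc enolate), buffered by TMEDA/AcOH, should remove both chlorines without touching the vinylogous ester.

**Step 8**
Reactants: 14 3-methoxy-2-(ArCH2)cyclobut-2-en-1-one; 10 1-methoxy-3-Ar-prop-1-yne
Product: 19 3,5-dimethoxy-2,4-bis(ArCH2)phenol (ring C closed; all-aromatic deacyl pentamer), via vinylketene 15 (not isolated), via vinylcyclobutenone 16 (not isolated), via dienylketene 17 (not isolated), via cyclohexadienone 18 (not isolated)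
Conditions: PhMe (degassed), 110 °C, sealed tube, argon; 10 (1.3 equiv)
Reagents that add atoms: none
Why: Heat opens 14 in a four-electron electrocyclic step to (2-methoxyvinyl)ketene 15, which adds [2+2] to the triple bond of 10 to give vinylcyclobutenone 16; a second four-electron opening gives dienylketene 17, six-electron electrocyclisation gives cyclohexadienone 18, and enolisation gives phenol 19. The closest known reaction type is the Danheiser benzannulation of cyclobutenones with alkoxyalkynes, used here with a cyclobutenone that already carries a 3-alkoxy group so that the new ring has the 1,3,5-trioxygen pattern. Ring C is the only ring closed, by thermal disrotatory 6π electrocyclisation of the ketene carbon C1 onto the terminal CH2 (C6) of 17, after the [2+2] step has made the C1–C2 and C3–C4 bonds. No stereocentre remains in 19 (the quaternary carbon of racemic 16 becomes planar on ring opening), so no stereocontrol element is needed. The selectivity needed is regiochemical, in the ketene–ynol ether [2+2]: the alkyne carbon remote from oxygen is the nucleophilic one and bonds to the electrophilic ketene carbon C1, which puts the two ArCH2 arms on C2 and C4 and alternates O and C substituents around the ring. A methyl ynol ether is chosen because it cannot lose an alkene by a retro-ene path at this temperature, and since both partners carry the same Ar group only one pentamer can result.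

**Step 9**
Reactants: 19 3,5-dimethoxy-2,4-bis(ArCH2)phenol
Product: 20 1,3,5-trimethoxy-2,4-bis(ArCH2)benzene (pentadecamethyl ether of the deacyl pentamer)
Conditions: MeI, K2CO3, acetone, 50 °C
Reagents that add atoms: iodomethane CI
Why: Williamson O-methylation of the single phenol makes ring C a trimethoxyarene like the other four rings, so that one acylation protocol serves all five rings and no aryl ester can form.

**Step 10**
Reactants: 20 1,3,5-trimethoxy-2,4-bis(ArCH2)benzene
Product: 21 pentabutanoyl derivative of 20 (one butanoyl group on the free ring carbon of rings B, C, D and on one of the two equivalent free carbons of rings A and E)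
Conditions: n-PrCOCl (6 equiv), SnCl4 (6 equiv), CH2Cl2, –20 → 0 °C
Reagents that add atoms: butanoyl chloride CCCC(Cl)=O
Why: Friedel–Crafts acylation works because every remaining ring C–H lies ortho/para to three methoxy groups, the first acyl group deactivates its ring so that rings A and E should take up only one, and SnCl4 at low temperature is chosen to limit ipso attack at the bridge-bearing carbons.

**Step 11**
Reactants: 21 pentabutanoyl pentadecamethyl ether
Product: 22 pentabutanoyl pentadecaphenol (all fifteen OMe replaced by OH)
Conditions: BBr3 (excess), CH2Cl2, –78 °C → rt; then MeOH/H2O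
Reagents that add atoms: none
Why: Boron tribromide cleaves aryl methyl ethers through their oxonium–borane adducts (the ten ortho to a carbonyl group helped by chelation), and the five acyl groups lower the electron density of the rings and so should protect the diarylmethane bridges from acid-induced cleavage.

**Step 12**
Reactants: 22 pentabutanoyl pentadecaphenol
Product: 23 target CNP0188003.0
Conditions: NaOMe (excess), MeI (4.2 equiv), MeOH, 0 °C → rt, argon; then aq. HCl
Reagents that add atoms: iodomethane CI
Why: Alkylative dearomatisation of acylphloroglucinol anions with iodomethane should take place at the only unsubstituted ring carbons (one each in rings A and E), the second methylation at the same least hindered carbon gives the 4,4-dimethyl β-triketone (acylfilicinic acid type) whose weakly nucleophilic anion stops further reaction of that ring, and no stereocentre is formed.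

**Compound list**

1 | 1,3,5-trimethoxybenzene | COc1cc(OC)cc(OC)c1 | starting material
2 | formaldehyde | C=O | starting material
3 | bis(2,4,6-trimethoxyphenyl)methane | COc1cc(OC)cc(OC)c1Cc1c(OC)cc(OC)cc1OC | intermediate
4 | 2,4,6-trimethoxy-3-[(2,4,6-trimethoxyphenyl)methyl]benzaldehyde (ArCHO) | O=Cc1c(OC)cc(OC)c(Cc2c(OC)cc(OC)cc2OC)c1OC | intermediate
5 | {2,4,6-trimethoxy-3-[(2,4,6-trimethoxyphenyl)methyl]phenyl}methanol (ArCH2OH) | OCc1c(OC)cc(OC)c(Cc2c(OC)cc(OC)cc2OC)c1OC | intermediate
6 | trichloroethylene | ClC=C(Cl)Cl | starting material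
7 | (E)-1,2-dichloro-1-methoxyethene | CO/C(Cl)=C\Cl | intermediate
8 | lithium methoxyacetylide | [Li]C#COC | intermediate (not isolated)
9 | ArCH2 methanesulfonate (benzylic mesylate) | CS(=O)(=O)OCc1c(OC)cc(OC)c(Cc2c(OC)cc(OC)cc2OC)c1OC | intermediate (not isolated)
10 | 1-methoxy-3-Ar-prop-1-yne | COC#CCc1c(OC)cc(OC)c(Cc2c(OC)cc(OC)cc2OC)c1OC | intermediate
11 | trichloroacetyl chloride | O=C(Cl)C(Cl)(Cl)Cl | starting material
12 | dichloroketene | O=C=C(Cl)Cl | intermediate (not isolated)
13 | 4,4-dichloro-3-methoxy-2-(ArCH2)cyclobut-2-en-1-one | COC1=C(Cc2c(OC)cc(OC)c(Cc3c(OC)cc(OC)cc3OC)c2OC)C(=O)C1(Cl)Cl | intermediate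
14 | 3-methoxy-2-(ArCH2)cyclobut-2-en-1-one | COC1=C(Cc2c(OC)cc(OC)c(Cc3c(OC)cc(OC)cc3OC)c2OC)C(=O)C1 | intermediate
15 | 3-methoxy-2-(ArCH2)buta-1,3-dien-1-one (vinylketene) | O=C=C(Cc1c(OC)cc(OC)c(Cc2c(OC)cc(OC)cc2OC)c1OC)C(OC)=C | intermediate (not isolated)
16 | racemic 3-methoxy-4-(1-methoxyethenyl)-2,4-bis(ArCH2)cyclobut-2-en-1-one (vinylcyclobutenone) | O=C1C(Cc2c(OC)cc(OC)c(Cc3c(OC)cc(OC)cc3OC)c2OC)=C(OC)C1(Cc1c(OC)cc(OC)c(Cc2c(OC)cc(OC)cc2OC)c1OC)C(OC)=C | intermediate (not isolated)
17 | (3E)-3,5-dimethoxy-2,4-bis(ArCH2)hexa-1,3,5-trien-1-one (dienylketene) | O=C=C(Cc1c(OC)cc(OC)c(Cc2c(OC)cc(OC)cc2OC)c1OC)/C(OC)=C(\C(OC)=C)Cc1c(OC)cc(OC)c(Cc2c(OC)cc(OC)cc2OC)c1OC | intermediate (not isolated)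
18 | 3,5-dimethoxy-2,4-bis(ArCH2)cyclohexa-2,4-dien-1-one | O=C1CC(OC)=C(Cc2c(OC)cc(OC)c(Cc3c(OC)cc(OC)cc3OC)c2OC)C(OC)=C1Cc1c(OC)cc(OC)c(Cc2c(OC)cc(OC)cc2OC)c1OC | intermediate (not isolated)
19 | 3,5-dimethoxy-2,4-bis(ArCH2)phenol | Oc1cc(OC)c(Cc2c(OC)cc(OC)c(Cc3c(OC)cc(OC)cc3OC)c2OC)c(OC)c1Cc1c(OC)cc(OC)c(Cc2c(OC)cc(OC)cc2OC)c1OC | intermediate
20 | 1,3,5-trimethoxy-2,4-bis(ArCH2)benzene | COc1cc(OC)c(Cc2c(OC)cc(OC)c(Cc3c(OC)cc(OC)cc3OC)c2OC)c(OC)c1Cc1c(OC)cc(OC)c(Cc2c(OC)cc(OC)cc2OC)c1OC | intermediate
21 | pentabutanoyl pentadecamethyl ether (one butanoyl on each of rings A to E) | COc1c(C(=O)CCC)c(OC)c(Cc2c(OC)c(C(=O)CCC)c(OC)c(Cc3c(OC)c(C(=O)CCC)c(OC)cc3OC)c2OC)c(OC)c1Cc1c(OC)c(C(=O)CCC)c(OC)c(Cc2c(OC)c(C(=O)CCC)c(OC)cc2OC)c1OC | intermediate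
22 | pentabutanoyl pentadecaphenol | Oc1c(C(=O)CCC)c(O)c(Cc2c(O)c(C(=O)CCC)c(O)c(Cc3c(O)c(C(=O)CCC)c(O)cc3O)c2O)c(O)c1Cc1c(O)c(C(=O)CCC)c(O)c(Cc2c(O)c(C(=O)CCC)c(O)cc2O)c1O | intermediate
23 | CNP0188003.0 (rings A and E as 2-butanoyl-4,4-dimethyl triketone enols, rings B, C, D as butanoylphloroglucinols, four CH2 bridges) | CCCC(=O)C1=C(O)C(C)(C)C(O)=C(Cc2c(O)c(Cc3c(O)c(Cc4c(O)c(CC5=C(O)C(C)(C)C(O)=C(C(=O)CCC)C5=O)c(O)c(C(=O)CCC)c4O)c(O)c(C(=O)CCC)c3O)c(O)c(C(=O)CCC)c2O)C1=O | target

**Step count**

Total: 12 steps. Longest linear sequence: 11 steps (steps 1–3 and 5–12; step 4 is a side branch).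

**Steps most likely to fail**

Step 8. The 3-methoxy group makes 14 a push–pull cyclobutenone, so its ring opening may be slower than thermal decay of the ynol ether. The phenol that forms may also trap ketene 15 as an aryl ester. The cascade could therefore stall at 16 or end in oligomers. The fallback builds the pentamer around a preformed ring C by Friedel–Crafts benzylation; it sets out from 1 and 3 and comes back at 20. Compound 1 would be formylated twice under forcing Vilsmeier–Haack conditions (excess POCl3/DMF, 80 °C) to 2,4,6-trimethoxybenzene-1,3-dicarbaldehyde F1. NaBH4 reduction would give (2,4,6-trimethoxy-1,3-phenylene)dimethanol F2. F2 would then be condensed with an excess of diarylmethane 3 under catalytic Sc(OTf)3 in CH2Cl2. All four free positions of 3 are equivalent, so each benzylic cation from F2 installs one Ar arm and 20 should form directly, with excess 3 recovered.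

Step 12. After the first methylation of rings A and E, the anions of all five rings can still be alkylated at bridge-bearing carbons or at oxygen. Methoxide can also start exchange of the methylene bridges through quinone methide fragments. The risk is therefore loss of site selectivity and scrambling of the chain. The fallback brings in rings A and E already methylated and joins them with formaldehyde; it sets out from 5, 1 and 2 and comes back at 23, and it gives up the late methylation of the pentamer. Alcohol 5 would be condensed with an excess of 1 (cat. Sc(OTf)3, CH2Cl2) to the linear permethyl trimer F3, which corresponds to rings B, C and D. F3 would take one butanoyl group per ring (n-PrCOCl, SnCl4) to give the tris-butanoyl nonamethyl ether F4, and BBr3 would then give the tris-butanoyl nonaphenol F5, whose two outer rings each keep one free ring carbon. Separately, commercial 1-(2,4,6-trihydroxyphenyl)butan-1-one would be C-dimethylated (MeI, NaOMe, MeOH) to 2-butanoylfilicinic acid F6; on this monomer the dearomatising methylation is the classical preparation. F5, an excess of F6 and formaldehyde 2 in dilute aqueous NaOH at 0 °C should then form the two outer methylene bridges and give 23.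

Step 10. The free carbons of rings B, C and D are shielded by two flanking methoxy groups, so acylation there may be incomplete while rings A and E begin to take up a second acyl group. The acylium ion or the acid formed may also attack the bridge-bearing carbons and cause bridge migration or cleavage. The fallback replaces electrophilic by anionic acylation; it sets out from 20 and comes back at 21. Each remaining ring C–H lies between two methoxy groups, so five-fold directed ortho-lithiation (n-BuLi, TMEDA, THF, 0 °C) should give the pentalithio derivative F7 (not isolated). Quenching F7 with N-methoxy-N-methylbutanamide should give 21 with no acid present.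

**Further compounds**

F1 | step 8 | 2,4,6-trimethoxybenzene-1,3-dicarbaldehyde | O=Cc1c(OC)cc(OC)c(C=O)c1OC
F2 | step 8 | (2,4,6-trimethoxy-1,3-phenylene)dimethanol | OCc1c(OC)cc(OC)c(CO)c1OC
F3 | step 12 | linear permethyl trimer, 1,3,5-trimethoxy-2-(ArCH2)benzene | COc1cc(OC)cc(OC)c1Cc1c(OC)cc(OC)c(Cc2c(OC)cc(OC)cc2OC)c1OC
F4 | step 12 | tris-butanoyl nonamethyl ether of the trimer (one butanoyl per ring) | CCCC(=O)c1c(OC)c(Cc2c(OC)cc(OC)c(C(=O)CCC)c2OC)c(OC)c(Cc2c(OC)cc(OC)c(C(=O)CCC)c2OC)c1OC
F5 | step 12 | tris-butanoyl nonaphenol trimer | CCCC(=O)c1c(O)c(Cc2c(O)cc(O)c(C(=O)CCC)c2O)c(O)c(Cc2c(O)cc(O)c(C(=O)CCC)c2O)c1O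
F6 | step 12 | 2-butanoylfilicinic acid (2-butanoyl-3,5-dihydroxy-4,4-dimethylcyclohexa-2,5-dien-1-one) | CCCC(=O)C1=C(O)C(C)(C)C(O)=CC1=O
F7 | step 10 | pentalithio derivative of 20 (one lithium on each ring between two methoxy groups) | COc1c([Li])c(OC)c(Cc2c(OC)c([Li])c(OC)c(Cc3c(OC)c([Li])c(OC)cc3OC)c2OC)c(OC)c1Cc1c(OC)c([Li])c(OC)c(Cc2c(OC)c([Li])c(OC)cc2OC)c1OC
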